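**Retrosynthetic overview**
1. Target ⇒ (3R,3'R,6'R)-lutein + 2 × α-linolenic acid, joined by one double O-acylation as the last step.
2. Lutein ⇒ C10 + C20 + C10. One Wittig forms C7'=C8' (C30 phosphonium salt + ε-ring C10 hydroxy-aldehyde). The other forms C7=C8 (β-ring C10 phosphonium salt + crocetindial).
3. Both C10 units ⇒ the two enantiomers of safranal 3,4-epoxide. Hydride SN2 opening gives the 3R β-ring. SmI2 vinylogous reductive opening with α-protonation gives the 3'R,6'R ε-ring.
4. Epoxides ⇒ safranal by an enantioselective, metal-free oxaziridinium-catalysed distal epoxidation, run once with each catalyst enantiomer. This sets the first stereocentres of each half.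
5. Ring order: no carbocycle is built, because both six-membered rings are bought in as safranal. Only the oxiranes are formed (β-series first, ε-series second) and opened again.

Catalyst key: cat-A = N-[cis-2,2-dimethyl-4-(4-methylsulfonylphenyl)-1,3-dioxan-5-yl]-3,4-dihydroisoquinolinium tetraphenylborate. TPPP = tetraphenylphosphonium monoperoxysulfate.

The first run shows the sense of induction of cat-A on 1 and settles the choice of enantiomer for each of steps 1 and 7.

**Step 1**
Reactants: 1 safranal (2,6,6-trimethylcyclohexa-1,3-diene-1-carbaldehyde)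
Product: 2 (1R,6S)-2,4,4-trimethyl-7-oxabicyclo[4.1.0]hept-2-ene-3-carbaldehyde (safranal 3,4-epoxide of the β-series)
Conditions: cat-A (10 mol %, enantiomer giving the (1R,6S) epoxide), TPPP (2 equiv), CHCl3, −40 °C
Reagents that add atoms: tetraphenylphosphonium monoperoxysulfate (TPPP), OOS(=O)(=O)[O-].c1ccc(cc1)[P+](c1ccccc1)(c1ccccc1)c1ccccc1
Why: Proposed new method: oxaziridinium (iminium-salt/peroxymonosulfate) catalysis has not been used on a cyclic 2,4-dienal, but the electrophilic oxygen should go only to the distal cis C3=C4 bond (C5=C6 is tetrasubstituted, shielded by CMe2 and deactivated by CHO, and the hindered CHO is inert to TPPP without water at −40 °C), and this bond, a ring cis-alkene with a π-substituent on one carbon and a CH2 on the other, shows the catalyst the same pattern as 2,2-dimethyl-2H-chromenes, its best substrates, so that one concerted syn oxygen transfer to one enantiotopic face sets both oxirane carbons (1R,6S, about 90% ee expected); the closest known reaction types are the Page-type iminium-salt epoxidation of chromenes and the γ,δ-selective peracid/dioxirane epoxidation of dienoates.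

**Step 2**
Reactants: 2 (1R,6S)-epoxy aldehyde
Product: 3 (1R)-4-(hydroxymethyl)-3,5,5-trimethylcyclohex-3-en-1-ol ((3R)-3-hydroxy-β-cyclogeraniol)
Conditions: LiAlH4 (2 equiv), Et2O, 0 °C → rt; H2O/NaOH work-up
Reagents that add atoms: none
Why: Hydride reduction with regioselective vinyl-oxirane opening: LiAlH4 reduces CHO 1,2 and then opens the oxirane by SN2 attack at the π-activated allylic carbon C4 (SN2' at the fully substituted C6 next to CMe2 is blocked), and since the C3–O bond is never broken the carbinol keeps its configuration (the descriptor becomes R only through a priority change).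

**Step 3**
Reactants: 3 (3R)-3-hydroxy-β-cyclogeraniol
Product: 4 {[(4R)-4-hydroxy-2,6,6-trimethylcyclohex-1-en-1-yl]methyl}triphenylphosphonium bromide
Conditions: PPh3·HBr (1.05 equiv), MeOH, rt, 24 h; recrystallise
Reagents that add atoms: triphenylphosphine hydrobromide, [Br-].c1ccc(cc1)[PH+](c1ccccc1)c1ccccc1
Why: Standard phosphonium-salt formation from an allylic alcohol: only the primary allylic OH ionises, PPh3 traps the allyl cation at its unhindered primary end, the homoallylic secondary OH is inert, and crystallisation of the salt raises the ee.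

**Step 4**
Reactants: 4 C10 phosphonium bromide; 5 crocetindial ((2E,4E,6E,8E,10E,12E,14E)-2,6,11,15-tetramethylhexadeca-2,4,6,8,10,12,14-heptaenedial)
Product: 7 all-E-(3R)-3-hydroxy-8'-apo-β-caroten-8'-al (β-citraurin), via C10 ylide 6 (not isolated)
Conditions: 5 (2.5 equiv, excess recovered), NaOMe (1.1 equiv, slow addition), CH2Cl2/MeOH, 0 °C → rt, dark
Reagents that add atoms: none
Why: Wittig olefination: the hindered β-cyclogeranyl-type ylide gives the 7E alkene (7Z is sterically prohibitive), and mono-olefination is secured by the excess dialdehyde and by the lower electrophilicity of the longer C30 polyenal.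

**Step 5**
Reactants: 7 β-citraurin
Product: 8 all-E-(3R)-8'-apo-β-carotene-3,8'-diol (β-citraurol)
Conditions: NaBH4, EtOH/THF, 0 °C
Reagents that add atoms: none
Why: Plain 1,2-borohydride reduction of a polyenal, which leaves the polyene and the C3 carbinol untouched.

**Step 6**
Reactants: 8 β-citraurol
Product: 9 [(3R)-3-hydroxy-8'-apo-β-caroten-8'-yl]triphenylphosphonium bromide
Conditions: PPh3·HBr (1.0 equiv), CH2Cl2/MeOH, 0 °C → rt, dark
Reagents that add atoms: triphenylphosphine hydrobromide, [Br-].c1ccc(cc1)[PH+](c1ccccc1)c1ccccc1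
Why: The same allylic alcohol → phosphonium salt reaction that turns retinol into the retinyl salt: the polyenylic primary OH ionises far faster than the ring OH, and PPh3 adds at the terminal CH2.

**Step 7**
Reactants: 1 safranal
Product: 10 (1S,6R)-2,4,4-trimethyl-7-oxabicyclo[4.1.0]hept-2-ene-3-carbaldehyde (safranal 3,4-epoxide of the ε-series)
Conditions: cat-A (10 mol %, enantiomer giving the (1S,6R) epoxide), TPPP (2 equiv), CHCl3, −40 °C
Reagents that add atoms: tetraphenylphosphonium monoperoxysulfate (TPPP), OOS(=O)(=O)[O-].c1ccc(cc1)[P+](c1ccccc1)(c1ccccc1)c1ccccc1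
Why: Proposed new method: the mirror-image run of step 1, in which the oxaziridinium formed from the enantiomeric iminium salt transfers its oxygen in a concerted syn manner to the other enantiotopic face of the distal cis C3=C4 bond (same regiochemical and recognition arguments, closest known type the iminium-salt epoxidation of 2,2-dimethylchromenes) and so sets both oxirane carbons as 1S,6R.

**Step 8**
Reactants: 10 (1S,6R)-epoxy aldehyde
Product: 12 (1R,4R)-4-hydroxy-2,6,6-trimethylcyclohex-2-ene-1-carbaldehyde ((3R,6R)-3-hydroxy-α-cyclocitral), via samarium dienolate 11 (not isolated)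
Conditions: SmI2 (2.1 equiv, 0.1 M in THF, dropwise), MeOH (5 equiv), THF, −90 °C, 10 min; pH 7 buffer; use at once
Reagents that add atoms: none
Why: Molander-type SmI2 reduction of a γ,δ-epoxy-α,β-unsaturated carbonyl compound: two electron transfers to the enal cleave the allylic C4–O bond and give dienolate 11, whose kinetic α-protonation places the double bond at C4=C5 and creates C6, the proton entering on the face of the pseudo-equatorial C3–O–Sm group (Sm-bound MeOH) because the other face is blocked by the axial C1 methyl, so H-6 ends cis and CHO trans to the 3-OH (1R,4R) while C3 keeps its C–O bond.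

**Step 9**
Reactants: 9 C30 phosphonium bromide; 12 (3R,6R)-3-hydroxy-α-cyclocitral
Product: 14 all-E-(3R,3'R,6'R)-β,ε-carotene-3,3'-diol (lutein), via C30 ylide 13 (not isolated)
Conditions: NaHMDS (1.0 equiv), THF, −78 °C; then 12, −78 → 0 °C; then n-heptane, reflux, N2 (Z → E)
Reagents that add atoms: none
Why: Wittig olefination: the preformed, weakly basic polyenyl ylide adds to the non-conjugated aldehyde faster than it removes the hindered tertiary H-6', so 6'R is carried through, and the E/Z mixture at C7'=C8' converges thermally on all-E because 7'Z is strained.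

**Step 10**
Reactants: 14 lutein; 15 α-linolenic acid ((9Z,12Z,15Z)-octadeca-9,12,15-trienoic acid)
Product: 16 (3R,3'R,6'R)-lutein di-α-linolenate (CNP0400996.1)
Conditions: 15 (2.4 equiv), DCC (2.4 equiv), DMAP (0.3 equiv), CH2Cl2, rt, Ar, dark
Reagents that add atoms: none
Why: Steglich esterification acylates at oxygen without breaking either C–O bond, so 3R and 3'R are retained, and the neutral conditions spare the ionisable allylic 3'-position, the polyene and the skipped Z-trienes.

**Compound list**
1 | safranal | CC1=C(C=O)C(C)(C)CC=C1 | starting material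
2 | (1R,6S)-2,4,4-trimethyl-7-oxabicyclo[4.1.0]hept-2-ene-3-carbaldehyde | O=CC1=C(C)[C@H]2O[C@H]2CC1(C)C | intermediate
3 | (1R)-4-(hydroxymethyl)-3,5,5-trimethylcyclohex-3-en-1-ol | O[C@@H]1CC(C)=C(CO)C(C)(C)C1 | intermediate
4 | {[(4R)-4-hydroxy-2,6,6-trimethylcyclohex-1-en-1-yl]methyl}triphenylphosphonium bromide | O[C@@H]1CC(C)=C(C[P+](c2ccccc2)(c2ccccc2)c2ccccc2)C(C)(C)C1.[Br-] | intermediate
5 | crocetindial (all-E) | O=C/C(C)=C/C=C/C(C)=C/C=C/C=C(C)/C=C/C=C(C)/C=O | starting material
6 | C10 ylide of 4 | O[C@@H]1CC(C)=C(C=P(c2ccccc2)(c2ccccc2)c2ccccc2)C(C)(C)C1 | intermediate (not isolated)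
7 | β-citraurin, all-E-(3R)-3-hydroxy-8'-apo-β-caroten-8'-al | O[C@@H]1CC(C)=C(/C=C/C(C)=C/C=C/C(C)=C/C=C/C=C(C)/C=C/C=C(C)/C=O)C(C)(C)C1 | intermediate
8 | β-citraurol, all-E-(3R)-8'-apo-β-carotene-3,8'-diol | O[C@@H]1CC(C)=C(/C=C/C(C)=C/C=C/C(C)=C/C=C/C=C(C)/C=C/C=C(C)/CO)C(C)(C)C1 | intermediate
9 | [(3R)-3-hydroxy-8'-apo-β-caroten-8'-yl]triphenylphosphonium bromide | O[C@@H]1CC(C)=C(/C=C/C(C)=C/C=C/C(C)=C/C=C/C=C(C)/C=C/C=C(C)/C[P+](c2ccccc2)(c2ccccc2)c2ccccc2)C(C)(C)C1.[Br-] | intermediate
10 | (1S,6R)-2,4,4-trimethyl-7-oxabicyclo[4.1.0]hept-2-ene-3-carbaldehyde | O=CC1=C(C)[C@@H]2O[C@@H]2CC1(C)C | intermediate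
11 | samarium(III) alkoxide-dienolate, drawn as its dienol (1R)-4-(hydroxymethylidene)-3,5,5-trimethylcyclohex-2-en-1-ol | OC=C1C(C)=C[C@H](O)CC1(C)C | intermediate (not isolated)
12 | (1R,4R)-4-hydroxy-2,6,6-trimethylcyclohex-2-ene-1-carbaldehyde (OH and CHO trans) | O=C[C@H]1C(C)=C[C@H](O)CC1(C)C | intermediate
13 | C30 ylide of 9 | O[C@@H]1CC(C)=C(/C=C/C(C)=C/C=C/C(C)=C/C=C/C=C(C)/C=C/C=C(C)/C=P(c2ccccc2)(c2ccccc2)c2ccccc2)C(C)(C)C1 | intermediate (not isolated)
14 | (3R,3'R,6'R)-lutein | O[C@@H]1CC(C)=C(/C=C/C(C)=C/C=C/C(C)=C/C=C/C=C(C)/C=C/C=C(C)/C=C/[C@H]2C(C)=C[C@H](O)CC2(C)C)C(C)(C)C1 | intermediate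
15 | α-linolenic acid | CC/C=C\C/C=C\C/C=C\CCCCCCCC(=O)O | starting material
16 | (3R,3'R,6'R)-lutein di-α-linolenate | CC/C=C\C/C=C\C/C=C\CCCCCCCC(=O)O[C@@H]1CC(C)=C(/C=C/C(C)=C/C=C/C(C)=C/C=C/C=C(C)/C=C/C=C(C)/C=C/[C@H]2C(C)=C[C@H](OC(=O)CCCCCCC/C=C\C/C=C\C/C=C\CC)CC2(C)C)C(C)(C)C1 | target

**Total step count:** 10. **Longest linear sequence:** 8 (steps 1–6, 9, 10).

**Three steps most likely to fail**

*Step 1 (the new epoxidation; step 7 is the same reaction with the mirror-image catalyst).* The risks are insufficient ee, oxidation of the CHO group, and opening of the vinyl oxirane by the acidic sulfate.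

The fallback uses known chemistry. It sets out from 1 and comes back at 12 and at 3.
- 1 is epoxidised without a chiral catalyst (mCPBA, NaHCO3, CH2Cl2, 0 °C; a Prilezhaev reaction that is distal-selective on dienals) to the racemic safranal 3,4-epoxide F1.
- F1 is opened with SmI2/MeOH as in step 8 to the racemic trans-hydroxy aldehyde F2.
- Lipase-catalysed acylation follows (Pseudomonas lipase, vinyl acetate; this resolution is established for 3-hydroxy-ε and 3-hydroxy-β end groups). Run to slightly beyond 50% conversion, it leaves 12 unreacted and gives the (1S,4S)-acetate F3.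
- F3 is de-acetylated with the same lipase in pH 7 buffer to the (1S,4S)-hydroxy aldehyde F4.
- A catalytic amount of DBU moves the double bond into conjugation. This is the known α- to β-cyclocitral isomerisation, which erases C6 and leaves C3. The product is (R)-3-hydroxy-β-cyclocitral F5.
- NaBH4 then gives 3.
- Because the two ring ends need opposite spatial configuration at C3, both enantiomers of the racemate are used.

*Step 8 (SmI2 opening).* The risks are pinacol coupling or over-reduction of the aldehyde, γ-protonation, and a poor facial ratio at C6. The cis epimer would at least be removable, because only it can close to a bicyclic lactol.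

The fallback sets out from 10 and comes back at 12. H-6 is delivered as hydride instead of as a proton.
- DIBAL-H (3.5 equiv, toluene, −78 → 0 °C) reduces the aldehyde and binds the oxirane oxygen.
- It then transfers hydride to C6 through a six-membered syn-SN2' transition state on the oxygen-bearing face. This gives the (1R,4R)-trans diol F6.
- The primary alcohol of F6 is oxidised selectively with TEMPO/PhI(OAc)2 to 12.

*Step 9 (Wittig of a long stabilised ylide with a hindered, epimerisable aldehyde).* The risks are a sluggish addition, epimerisation at C6', and drift of the aldehyde into conjugation.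

The fallback sets out from 12, with 7 as partner, and comes back at 14. The polarity is reversed.
- 12 is silylated (TBSCl, imidazole) to the TBS-ether aldehyde F7.
- F7 is reduced (NaBH4) to the primary alcohol F8.
- F8 is converted by Mitsunobu reaction with 1-phenyl-1H-tetrazole-5-thiol into the tetrazolyl sulfide F9.
- F9 is oxidised (ammonium molybdate/H2O2) to the tetrazolyl sulfone F10.
- The potassium anion of F10 (KHMDS, THF, −78 °C) adds to the C30 aldehyde 7 in a Julia–Kocienski olefination to give 3'-O-TBS-lutein F11.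
- TBAF then releases 14.
- In F10, C6' is no longer acidic, and steps 5 and 6 are no longer needed.

**Further compounds**
F1 | step 1 | (±)-2,4,4-trimethyl-7-oxabicyclo[4.1.0]hept-2-ene-3-carbaldehyde (racemate of 2 and 10) | O=CC1=C(C)C2OC2CC1(C)C
F2 | step 1 | (±)-trans-4-hydroxy-2,6,6-trimethylcyclohex-2-ene-1-carbaldehyde (racemate of 12 and F4) | O=CC1C(C)=CC(O)CC1(C)C
F3 | step 1 | (1S,4S)-4-acetoxy-2,6,6-trimethylcyclohex-2-ene-1-carbaldehyde | O=C[C@@H]1C(C)=C[C@@H](OC(C)=O)CC1(C)C
F4 | step 1 | (1S,4S)-4-hydroxy-2,6,6-trimethylcyclohex-2-ene-1-carbaldehyde | O=C[C@@H]1C(C)=C[C@@H](O)CC1(C)C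
F5 | step 1 | (4R)-4-hydroxy-2,6,6-trimethylcyclohex-1-ene-1-carbaldehyde ((R)-3-hydroxy-β-cyclocitral) | O[C@@H]1CC(C)=C(C=O)C(C)(C)C1
F6 | step 8 | (1R,4R)-4-(hydroxymethyl)-3,5,5-trimethylcyclohex-2-en-1-ol | OC[C@H]1C(C)=C[C@H](O)CC1(C)C
F7 | step 9 | (1R,4R)-4-(tert-butyldimethylsilyloxy)-2,6,6-trimethylcyclohex-2-ene-1-carbaldehyde | O=C[C@H]1C(C)=C[C@H](O[Si](C)(C)C(C)(C)C)CC1(C)C
F8 | step 9 | [(1R,4R)-4-(tert-butyldimethylsilyloxy)-2,6,6-trimethylcyclohex-2-en-1-yl]methanol | OC[C@H]1C(C)=C[C@H](O[Si](C)(C)C(C)(C)C)CC1(C)C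
F9 | step 9 | 5-({[(1R,4R)-4-(tert-butyldimethylsilyloxy)-2,6,6-trimethylcyclohex-2-en-1-yl]methyl}sulfanyl)-1-phenyl-1H-tetrazole | c1ccc(cc1)-n2nnnc2SC[C@H]3C(C)=C[C@H](O[Si](C)(C)C(C)(C)C)CC3(C)C
F10 | step 9 | 5-({[(1R,4R)-4-(tert-butyldimethylsilyloxy)-2,6,6-trimethylcyclohex-2-en-1-yl]methyl}sulfonyl)-1-phenyl-1H-tetrazole | c1ccc(cc1)-n2nnnc2S(=O)(=O)C[C@H]3C(C)=C[C@H](O[Si](C)(C)C(C)(C)C)CC3(C)C
F11 | step 9 | (3R,3'R,6'R)-3'-O-(tert-butyldimethylsilyl)lutein | O[C@@H]1CC(C)=C(/C=C/C(C)=C/C=C/C(C)=C/C=C/C=C(C)/C=C/C=C(C)/C=C/[C@H]2C(C)=C[C@H](O[Si](C)(C)C(C)(C)C)CC2(C)C)C(C)(C)C1
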